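## The problem

The target has no stereocenter; the difficulty is constitutional and sits in ring A, which carries the pyranone oxygen O1 at C8a, methoxy groups at C5, C7 and C8, and the carbonyl carbon C4 at C4a. C4a lies between two oxygen-bearing carbons, C5 and C8a, and a synthesis has to decide which of these two oxygens becomes O1: closure through the oxygen next to the C7/C8 pair gives the 5,7,8 pattern, closure through the other gives the 5,6,7 isomer, which would be carried to the end. Symmetric ring-A building blocks leave this decision to the selectivity of a demethylation, and a ring-A phenol in which the right oxygen alone is free is not a stock compound. The 5-methoxy group lies peri to the C4 carbonyl and is cleaved with chelation assistance by Lewis acids and hydrogen halides, and once a 5-hydroxyl is free, hot acid can open and re-close the pyranone and scramble the two patterns. Ring B (2,3,4-trimethoxyphenyl) is electron-rich and hindered at C2', and C2 of the pyranone is open to hydroxide and alkoxide, so the last steps should avoid hot acid, hot nucleophilic base and unselective oxidants. The feature on which the plan rests is that the methoxy groups at C5 and C8 stand para to each other on ring A, so that ring A is the dimethyl ether of a hydroquinone, whereas ring B has no para pair of methoxy groups. In the p-quinone that corresponds to ring A, C8a is an unsubstituted carbon, the β-carbon of both the C5 quinone carbonyl and the C4 ketone, and it lies six atoms from the enol oxygen on C2, so that O1 can be delivered to C8a and to no other carbon.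

## Retrosynthesis

**8 ⇒ 7.** The two O–CH3 bonds at C5 and C8 are cut. These are the two oxygens that stand para on ring A, so the cut turns the target into hydroquinone 7 and connects it with quinone 6; the other four methyl ethers are not touched and come from the starting materials. 7 is simpler only by two methyl groups, but it is at the oxidation level at which ring A can act as an electrophile. The forward reaction has to methylate the chelated 5-hydroxyl as well as the 8-hydroxyl without opening the pyranone.

**7 ⇒ 6 ⇒ 5 (key cut).** After the redox adjustment of 7 to 6, the O1–C8a bond is cut by a retro-oxa-Michael reaction. This gives acylquinone 5, with a hydrogen at C8a and O1 as the enol oxygen of a 1,3-diketone. The neighbouring cuts, O1–C2 and C4–C4a, both need a ring-A phenol whose hydroxyl at C8a has been told apart from three other oxygens beforehand. Cutting O1–C8a at the arene oxidation level (a dehydrogenative C–H/O–H coupling) would leave open whether the diketone closes on ring A or on ring B, since each enol oxygen has an ortho C–H of the other ring within reach. In 5 only ring A is electrophilic and only one of its carbons can be reached. 5 has one ring less than 6 and needs no differentiated ring-A oxygen. The forward reaction asks for a 6-endo addition of the enol oxygen to the doubly activated quinone carbon, followed by aromatization.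

**5 ⇒ 4.** The two quinone carbonyl groups at C5 and C8 go back to methyl ethers. 4 is a 2,4,5-trimethoxybenzoyl compound whose only free position ortho to the ketone is the future C8a; all six methyl ethers of the target are in place and no phenol occurs anywhere. What speaks for this cut is that ring A of 4 has the para pair of methoxy groups that an oxidative demethylation needs and ring B has not. The forward reaction asks the oxidant to take ring A before the enol of the diketone and to leave ring B alone.

**4 ⇒ 1 + 2 (through enolate 3).** The C2–C3 bond (flavone numbering) between the methylene carbon and the ring-B carbonyl is cut, a Claisen-type acylation. The other carbon–carbon bond of the diketone could be cut instead, but 1 and 2 are catalogue compounds and 1 already has the complete substitution pattern of ring A. The precursors are two monocyclic compounds. The forward reaction has to acylate at carbon and not at oxygen.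

## Roads not taken

Alternative 1: the cut most chemists would draw first, O1–C2 together with C2–C3, through an ortho-hydroxy ketone. 1,2,3,5-Tetramethoxybenzene A1 is acetylated with AlCl3, which also cleaves one ortho methyl ether, to 1-(2-hydroxy-3,4,6-trimethoxyphenyl)ethan-1-one A2. Aroylation with 2 and Baker–Venkataraman rearrangement give the o-hydroxy diketone A3, whose acid cyclodehydration (the forward key step, closure of O1–C2) gives 8; the chalcone variant closes the same bond oxidatively. The chosen plan is better for three reasons:
- In A1 both oxygens flanking the acylated carbon are methyl ethers, so the choice of O1 rests on the selectivity of a Lewis-acid demethylation and not on structure; cleavage at the other ortho ether leads straight to the 5,6,7 isomer.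
- The ring closure needs hot acid (or iodine in DMSO, which releases HI) next to the peri 5-methoxy group.
- It takes four steps from A1, against three for the chosen route.

Alternative 2: cut C4–C4a, with O1–C2 made first, which closes the pyranone at carbon. 2,3,5-Trimethoxyphenol A4 adds to methyl 3-(2,3,4-trimethoxyphenyl)prop-2-ynoate A5 (oxa-Michael), and the ester is saponified to the (Z)-3-aryloxyacrylic acid A6. Friedel–Crafts acylation (the forward key step, P2O5 in MeSO3H) then closes the ring at the only free carbon ortho to the aryl ether oxygen, which is activated by an ortho and a para methoxy group. The closure is regiochemically unambiguous, but the problem is only moved. A4 must have the terminal oxygen of its 1,2,3-trioxygenated triad free and the middle one methylated; it is not a stock compound, and a protect, oxidize, methylate, deprotect sequence is needed to make it. A5 has to be made as well, and the closure runs in strong acid. The run-up alone is longer than the whole of the chosen route.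

Alternative 3: cut both bonds to C4 (C4–C4a and C3–C4) and O1–C2, a three-component assembly. 2-Iodo-3,5,6-trimethoxyphenol A7, carbon monoxide A8 and 1-ethynyl-2,3,4-trimethoxybenzene A9 are joined by carbonylative Sonogashira coupling (Pd(PPh3)4, CuI, amine base) to the o-hydroxyaryl ynone A10, which closes 6-endo to 8 in the same flask. This is the most convergent cut. However, A7 would have to come from A4 by iodination, and A4 has two activated free positions, so the regiochemical question returns twice: first for the phenol, then for the iodide. A9 is itself two steps from commercial material, and 5-exo closure competes with 6-endo closure. The chosen plan needs neither a differentiated phenol nor a halide.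

Key step: step 2

Remark on the chemistry: 1 and 2 are taken as catalogue compounds (2 is otherwise made from the commercial acid with oxalyl chloride), and 1,3-diketones are drawn in the diketo form although they exist largely as chelated enols.

## Route

Step 1
Reactants: 1 1-(2,4,5-trimethoxyphenyl)ethan-1-one; 2 2,3,4-trimethoxybenzoyl chloride
Product: 4 1-(2,4,5-trimethoxyphenyl)-3-(2,3,4-trimethoxyphenyl)propane-1,3-dione, via lithium enolate 3 (not isolated)
Conditions: LiN(SiMe3)2 (2.2 equiv), THF, −78 °C; then 2, −78 to 0 °C; 1 M HCl
Reagents that add atoms: none
Why: Claisen-type C-acylation of a preformed lithium enolate by an aroyl chloride; the second equivalent of amide base turns the product at once into its chelated lithium diketonate, which protects it from a second acylation and favours reaction at carbon. No stereocenter is formed.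

Step 2
Reactants: 4 1-(2,4,5-trimethoxyphenyl)-3-(2,3,4-trimethoxyphenyl)propane-1,3-dione
Product: 7 5,8-dihydroxy-7-methoxy-2-(2,3,4-trimethoxyphenyl)-4H-chromen-4-one, via acylquinone 5 (not isolated), via flavone-5,8-quinone 6 (not isolated)
Conditions: (NH4)2Ce(NO3)6 (4.4 equiv), MeCN/H2O (3:1), 0 °C; then aq. Na2S2O4, EtOAc, rt
Reagents that add atoms: water, O
Why: Proposed new method: tetravalent cerium takes an electron from ring A of 4, the only ring with a para pair of methoxy groups, water adds at the two ipso carbons and both methyl groups leave as methanol, which is the known oxidative demethylation to a p-quinone and gives 5; the closest known reaction type for what follows is the oxidative cyclization of a side-chain hydroxyl onto a freshly formed quinone, as used for pyranonaphthoquinones, together with the known addition of oxygen nucleophiles to C3 of 2-acyl-1,4-benzoquinones. In 5 the unsubstituted quinone carbon next to the acyl group (the future C8a) is the β-carbon of both the C5 quinone carbonyl and the C4 ketone, and the enol oxygen of the chelated diketone lies six atoms away, so the pyranone closes by a 6-endo-trig oxa-Michael addition that forms O1–C8a. Loss of the proton at C8a aromatizes the adduct to the hydroquinone, the excess oxidant takes it on to 6, and dithionite in the work-up returns all of the material to 7. No stereocenter is formed. The step needs three selectivities: ring A over ring B, secured by the para relationship of the C5 and C8 oxygens because ring B cannot give a p-quinone; O1–C8a over any other closure, secured by structure because the second enol oxygen would have to form a four-membered ring and the other free quinone carbon (C6) is out of reach and deactivated by the C7 methoxy group; and oxidation of the arene before the enol of the diketone, which is not secured and is the main risk. Water that adds first at the same quinone carbon would lead to the same product by cyclodehydration, so both orders of events converge.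

Step 3
Reactants: 7 5,8-dihydroxy-7-methoxy-2-(2,3,4-trimethoxyphenyl)-4H-chromen-4-one
Product: 8 5,7,8-trimethoxy-2-(2,3,4-trimethoxyphenyl)-4H-chromen-4-one (2',3',4',5,7,8-hexamethoxyflavone)
Conditions: Me2SO4 (6 equiv), K2CO3, acetone, reflux, N2
Reagents that add atoms: dimethyl sulfate, COS(=O)(=O)OC
Why: Williamson O-methylation of both hydroquinone hydroxyls; the free 8-hydroxyl reacts first and the 5-hydroxyl, hydrogen-bonded to the C4 carbonyl, follows at reflux with excess reagent. The medium is basic and non-nucleophilic, so neither the pyranone nor the methyl ethers are endangered and no acid-induced ring opening toward the 5,6,7 pattern can occur; air is excluded because the hydroquinone anion is easily re-oxidized to 6.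

## Compound list

1 | 1-(2,4,5-trimethoxyphenyl)ethan-1-one | CC(=O)c1cc(OC)c(OC)cc1OC | starting material
2 | 2,3,4-trimethoxybenzoyl chloride | COc1ccc(C(Cl)=O)c(OC)c1OC | starting material
3 | lithium 1-(2,4,5-trimethoxyphenyl)ethen-1-olate | [Li+].[O-]C(=C)c1cc(OC)c(OC)cc1OC | intermediate
4 | 1-(2,4,5-trimethoxyphenyl)-3-(2,3,4-trimethoxyphenyl)propane-1,3-dione | COc1ccc(C(=O)CC(=O)c2cc(OC)c(OC)cc2OC)c(OC)c1OC | intermediate
5 | 1-(4-methoxy-3,6-dioxocyclohexa-1,4-dien-1-yl)-3-(2,3,4-trimethoxyphenyl)propane-1,3-dione | COc1ccc(C(=O)CC(=O)C2=CC(=O)C(OC)=CC2=O)c(OC)c1OC | intermediate
6 | 7-methoxy-2-(2,3,4-trimethoxyphenyl)-4H-chromene-4,5,8-trione | COc1ccc(C2=CC(=O)C3=C(O2)C(=O)C(OC)=CC3=O)c(OC)c1OC | intermediate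
7 | 5,8-dihydroxy-7-methoxy-2-(2,3,4-trimethoxyphenyl)-4H-chromen-4-one | COc1ccc(-c2cc(=O)c3c(O)cc(OC)c(O)c3o2)c(OC)c1OC | intermediate
8 | 5,7,8-trimethoxy-2-(2,3,4-trimethoxyphenyl)-4H-chromen-4-one | COc1ccc(-c2cc(=O)c3c(OC)cc(OC)c(OC)c3o2)c(OC)c1OC | target

## Step count and risks

Total steps: 3. Longest linear sequence: 3 (1 → 4 → 7 → 8).

**Step 2 (key step, proposed new method).** The most likely failure is one-electron oxidation of the chelated enol of the diketone by tetravalent cerium in competition with oxidation of ring A, followed by coupling or α-oxygenation of the side chain. Next in likelihood is slow ring closure of 5, so that the reductive work-up comes too early and the reduced side chain closes through the wrong oxygen (the hydroxyl at the future C5, which is ortho to the ketone); the oxidant must therefore stay in excess until 5 is consumed. Lesser risks are hydrolysis of the vinylogous-ester methoxy group at C7 of 6 in the acidic aqueous medium and slow oxidative attack on ring B on long exposure.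

Fallback (known reaction types only; it sets out from 1 and comes back at 8): the oxidation is moved to a stage at which neither an enol nor ring B is present, and the ring oxygen is brought in by way of a halide.
- 1 is oxidized alone with (NH4)2Ce(NO3)6 to 2-acetyl-5-methoxycyclohexa-2,5-diene-1,4-dione F1.
- HBr adds at the quinone carbon next to the acetyl group, the same doubly activated carbon, to give 1-(2-bromo-3,6-dihydroxy-4-methoxyphenyl)ethan-1-one F2.
- Methylation with Me2SO4 and K2CO3 gives 1-(2-bromo-3,4,6-trimethoxyphenyl)ethan-1-one F3.
- C-acylation with 2 under the conditions of step 1 gives 1-(2-bromo-3,4,6-trimethoxyphenyl)-3-(2,3,4-trimethoxyphenyl)propane-1,3-dione F4.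
- Intramolecular Ullmann O-arylation of the enolate (CuI, K2CO3, DMF, heat) closes O1–C8a to 8.

The regiochemistry is still fixed by structure, at the price of two more steps.

**Step 1.** The most likely failure is O-acylation of the enolate, or acyl transfer to the amide base, by the hindered and electron-rich aroyl chloride, together with a second acylation of the product.

Fallback (it sets out from 1 and comes back at 4): the carbon–carbon bond is made at the aldehyde oxidation level, where O-acylation cannot occur. Lithium enolate 3 is added to 2,3,4-trimethoxybenzaldehyde F5 at −78 °C to give racemic 3-hydroxy-1-(2,4,5-trimethoxyphenyl)-3-(2,3,4-trimethoxyphenyl)propan-1-one F6, which is oxidized with Dess–Martin periodinane to 4.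

**Step 3.** The most likely failure is re-oxidation of the hydroquinone anion by traces of air before both oxygens are alkylated, and incomplete alkylation of the hydrogen-bonded 5-hydroxyl.

Fallback (it sets out from 7 and comes back at 8): the two hydroxyls are methylated in two operations. The unchelated 8-hydroxyl is capped first under mild conditions (MeI, K2CO3, DMF, rt, N2) to give 5-hydroxy-7,8-dimethoxy-2-(2,3,4-trimethoxyphenyl)-4H-chromen-4-one F7, which is no longer a hydroquinone and should be stable to air. The chelated 5-hydroxyl is then methylated as its sodium salt (NaH, MeI, DMF).

## Further compounds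

F1 | step 2 | 2-acetyl-5-methoxycyclohexa-2,5-diene-1,4-dione | CC(=O)C1=CC(=O)C(OC)=CC1=O
F2 | step 2 | 1-(2-bromo-3,6-dihydroxy-4-methoxyphenyl)ethan-1-one | CC(=O)c1c(Br)c(O)c(OC)cc1O
F3 | step 2 | 1-(2-bromo-3,4,6-trimethoxyphenyl)ethan-1-one | CC(=O)c1c(Br)c(OC)c(OC)cc1OC
F4 | step 2 | 1-(2-bromo-3,4,6-trimethoxyphenyl)-3-(2,3,4-trimethoxyphenyl)propane-1,3-dione | COc1ccc(C(=O)CC(=O)c2c(Br)c(OC)c(OC)cc2OC)c(OC)c1OC
F5 | step 1 | 2,3,4-trimethoxybenzaldehyde | COc1ccc(C=O)c(OC)c1OC
F6 | step 1 | 3-hydroxy-1-(2,4,5-trimethoxyphenyl)-3-(2,3,4-trimethoxyphenyl)propan-1-one (racemic) | COc1ccc(C(O)CC(=O)c2cc(OC)c(OC)cc2OC)c(OC)c1OC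
F7 | step 3 | 5-hydroxy-7,8-dimethoxy-2-(2,3,4-trimethoxyphenyl)-4H-chromen-4-one | COc1ccc(-c2cc(=O)c3c(O)cc(OC)c(OC)c3o2)c(OC)c1OC
A1 | alternative 1 | 1,2,3,5-tetramethoxybenzene | COc1cc(OC)c(OC)c(OC)c1
A2 | alternative 1 | 1-(2-hydroxy-3,4,6-trimethoxyphenyl)ethan-1-one | CC(=O)c1c(O)c(OC)c(OC)cc1OC
A3 | alternative 1 | 1-(2-hydroxy-3,4,6-trimethoxyphenyl)-3-(2,3,4-trimethoxyphenyl)propane-1,3-dione | COc1ccc(C(=O)CC(=O)c2c(O)c(OC)c(OC)cc2OC)c(OC)c1OC
A4 | alternative 2 | 2,3,5-trimethoxyphenol | COc1cc(O)c(OC)c(OC)c1
A5 | alternative 2 | methyl 3-(2,3,4-trimethoxyphenyl)prop-2-ynoate | COC(=O)C#Cc1ccc(OC)c(OC)c1OC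
A6 | alternative 2 | (Z)-3-(2,3,5-trimethoxyphenoxy)-3-(2,3,4-trimethoxyphenyl)prop-2-enoic acid | OC(=O)/C=C(\Oc1cc(OC)cc(OC)c1OC)c1ccc(OC)c(OC)c1OC
A7 | alternative 3 | 2-iodo-3,5,6-trimethoxyphenol | COc1cc(OC)c(OC)c(O)c1I
A8 | alternative 3 | carbon monoxide | [C-]#[O+]
A9 | alternative 3 | 1-ethynyl-2,3,4-trimethoxybenzene | COc1ccc(C#C)c(OC)c1OC
A10 | alternative 3 | 1-(2-hydroxy-3,4,6-trimethoxyphenyl)-3-(2,3,4-trimethoxyphenyl)prop-2-yn-1-one | COc1ccc(C#CC(=O)c2c(O)c(OC)c(OC)cc2OC)c(OC)c1OC
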